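**Retrosynthetic overview**

1. The last step removes two aryl TIPS ethers with fluoride. Before that, the threo-(7″R,8″R) arylglycerol arm is grown on the single free 4′-phenol of a mono-silylated (−)-matairesinol: O-alkylation with an (S)-oxazolidinone bromoacetimide, Evans syn-aldol with silylated vanillin, then borohydride release of the auxiliary.
2. The mono-silylated matairesinol comes from its 7′-oxo, 4′-O-benzyl precursor by one hydrogenolysis (C7′=O to CH2, OBn to OH).
3. Key disconnection: the γ-butyrolactone is the only ring that has to be made. It is cut at C4–C5 and C2–C3, which leaves an acyclic, achiral (E)-enone ArCH2–CH=CH–C(=O)Ar′ and an intact CH2–O–C(=O) unit bought as chloromethyl chloroformate.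
4. Enabling feature: in the lactone ring the segment C5–O1–C2(=O) is bracketed by the vicinal methines C4 and C3, and C3 carries the benzylic carbon C7′. With C7′ as a ketone, C3=C4 is polarised (C4 acceptor, C3 latent enolate). This matches a reagent whose O–CH2 carbon is turned into a donor by zinc and whose carbonate C=O stays an acceptor. The resulting β-keto lactone lets C3 settle trans to C4.
5. The enone is made by cross-metathesis of eugenol TIPS ether with the aryl vinyl ketone derived from O-benzylvanillin.

Key step: step 6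

Remark: locants are O1, C2(=O), C3, C4, C5 in the lactone, C7/C7′ for the benzylic carbons on C4/C3 and C7″–C9″ for the glycerol arm; the phosphoramidite enantiomer is chosen to deliver the R adduct from enone 6, and both antipodes are equally available.

**Step 1**
Reactants: 1 eugenol (4-allyl-2-methoxyphenol)
Product: 2 eugenol TIPS ether [(4-allyl-2-methoxyphenoxy)triisopropylsilane]
Conditions: TIPSCl, imidazole, DMF, rt
Reagents that add atoms: triisopropylsilyl chloride, CC(C)[Si](Cl)(C(C)C)C(C)C
Why: Imidazole-promoted O-silylation of a phenol; the bulky aryl TIPS ether should survive metathesis, organozinc, hydrogenolysis, carbonate base and boron triflate and should not migrate to a neighbouring phenoxide.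

**Step 2**
Reactants: 3 O-benzylvanillin (4-benzyloxy-3-methoxybenzaldehyde)
Product: 4 racemic 1-[4-(benzyloxy)-3-methoxyphenyl]prop-2-en-1-ol
Conditions: CH2=CHMgBr, THF, 0 °C; aq NH4Cl
Reagents that add atoms: vinylmagnesium bromide, C=C[Mg]Br
Why: Grignard 1,2-addition to a non-enolisable aromatic aldehyde; the racemic carbinol centre is erased in step 3.

**Step 3**
Reactants: 4 racemic 1-[4-(benzyloxy)-3-methoxyphenyl]prop-2-en-1-ol
Product: 5 1-[4-(benzyloxy)-3-methoxyphenyl]prop-2-en-1-one (aryl vinyl ketone)
Conditions: activated MnO2, CH2Cl2, rt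
Reagents that add atoms: none
Why: MnO2 oxidation of a doubly activated (benzylic and allylic) alcohol under neutral conditions, which should spare the polymerisation-prone vinyl ketone.

**Step 4**
Reactants: 2 eugenol TIPS ether; 5 aryl vinyl ketone
Product: 6 (E)-1-[4-(benzyloxy)-3-methoxyphenyl]-4-[3-methoxy-4-(triisopropylsilyloxy)phenyl]but-2-en-1-one
Conditions: (SIMes)Cl2Ru(=CH-C6H4-2-OiPr) (3 mol %), 1,4-benzoquinone (10 mol %), CH2Cl2, 40 °C
Reagents that add atoms: none
Why: Olefin cross-metathesis of a readily reacting allylarene with an electron-poor vinyl ketone that does not homodimerise is inherently cross- and E-selective, and benzoquinone should suppress Ru–H isomerisation of the allyl group.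

**Step 5**
Reactants: 7 chloromethyl chloroformate; 8 phenol
Product: 10 iodomethyl phenyl carbonate, via chloromethyl phenyl carbonate 9 (not isolated)
Conditions: pyridine, CH2Cl2, 0 °C; then NaI, acetone, 40 °C, dark
Reagents that add atoms: sodium iodide, [Na+].[I-]
Why: Acyl substitution at the chloroformate by phenol followed by Finkelstein exchange driven by precipitation of NaCl, which leaves the CH2–O–C(=O) unit intact with a phenoxide leaving group at one end and iodide at the other.

**Step 6**
Reactants: 6 (E)-enone; 10 iodomethyl phenyl carbonate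
Product: 13 (3S,4R)-3-[4-(benzyloxy)-3-methoxybenzoyl]-4-[3-methoxy-4-(triisopropylsilyloxy)benzyl]dihydrofuran-2(3H)-one, via bis(carbonatomethyl)zinc reagent 11 (not isolated), via open-chain zinc enolate 12 (not isolated)
Conditions: 10 (3.3 equiv), Et2Zn (1.5 equiv), PhMe, −40 °C; then 6, Cu(OTf)2 (5 mol %), BINOL bis(1-phenylethyl)amine phosphoramidite (10 mol %; axis and amine of unlike configuration, the enantiomer that gives the 4R lactone), −30 °C → rt; aq NH4Cl
Reagents that add atoms: none
Why: Proposed new method: iodine–zinc exchange turns the O–CH2–I carbon of 10, by nature an acceptor, into the chelate-stabilised donor 11, a chiral Cu(I)–phosphoramidite complex passes one CH2 group of 11 to the β-carbon C4 of the s-cis enone 6 (C4–C5 bond, a union of two acceptor carbons made possible by this polarity reversal), and the (Z)-zinc enolate 12 then attacks its own phenyl carbonate through C3 and expels phenoxide (C2–C3 bond). The closest known reaction types are the Cu/phosphoramidite-catalysed asymmetric conjugate addition of functionalised dialkylzincs to acyclic enones with in situ trapping of the zinc enolate, the conjugate addition of (acyloxymethyl)zinc–copper reagents to enones and conjugate addition–Dieckmann cascades; new is their merger through a C1 zinc reagent that carries its own acylating group. The γ-butyrolactone is closed by a favoured 5-(enolexo)-exo-trig acyl substitution, whereas O-acylation would need a seven-membered enol carbonate. C4 is set as R by the ligand, which must direct the copper-bound CH2 group to the Re face of C4, and C3 is set under thermodynamic control, because the β-keto lactone epimerises freely through its zinc chelate and enol and should settle on quench as the trans (3S,4R) isomer, so that both C3 epimers converge. The step needs regioselectivity (CH2 to C4, C=O to C3), 1,4- over 1,2-addition and exclusive transfer of the oxygenated group: the aryl ketone at C7′ fixes the polarity of C3=C4, soft zinc/copper species should leave aryl ketones, carbonates, silyl and benzyl ethers alone at these temperatures, and the excess of 10 drives the exchange to completion so that no ethyl group is left on zinc.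

**Step 7**
Reactants: 13 7′-oxo lactone
Product: 14 (3R,4R)-3-(4-hydroxy-3-methoxybenzyl)-4-[3-methoxy-4-(triisopropylsilyloxy)benzyl]dihydrofuran-2(3H)-one (4-O-TIPS-matairesinol)
Conditions: H2 (5 bar), 10% Pd/C, AcOH–EtOAc, 45 °C; then DBU (0.2 equiv), PhMe, rt
Reagents that add atoms: none
Why: Hydrogenolysis of an electron-rich benzylic ketone (C=O to CHOH to CH2) and O-debenzylation run on the same Pd surface, the aryl TIPS ether and the lactone are inert, and the brief base equilibration should return any cis isomer to the more stable trans (3R,4R) lactone.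

**Step 8**
Reactants: 15 (S)-4-benzyloxazolidin-2-one
Product: 16 (S)-4-benzyl-3-(2-bromoacetyl)oxazolidin-2-one
Conditions: n-BuLi, THF, −78 °C; BrCH2COBr, −78 → 0 °C
Reagents that add atoms: bromoacetyl bromide, BrCC(Br)=O
Why: N-acylation of the lithiated oxazolidinone, in which the acyl bromide reacts far faster than the alkyl bromide and the stereocentre is untouched.

**Step 9**
Reactants: 14 4-O-TIPS-matairesinol; 16 bromoacetyl imide
Product: 17 aryloxyacetyl imide: the 4′-O-CH2C(=O)-[(S)-4-benzyl-2-oxooxazolidin-3-yl] ether of 14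
Conditions: K2CO3, acetone, rt
Reagents that add atoms: none
Why: Williamson ether synthesis in which the only free OH of 14, the 4′-phenol on the C3 benzyl ring, displaces the activated α-bromide faster than it attacks the imide carbonyl, while the trans lactone is already the thermodynamic epimer.

**Step 10**
Reactants: 18 vanillin
Product: 19 3-methoxy-4-(triisopropylsilyloxy)benzaldehyde
Conditions: TIPSCl, imidazole, DMF, rt
Reagents that add atoms: triisopropylsilyl chloride, CC(C)[Si](Cl)(C(C)C)C(C)C
Why: Imidazole-promoted O-silylation of a phenol, which gives the same protecting group as in 2 so that one final operation frees both phenols.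

**Step 11**
Reactants: 17 aryloxyacetyl imide; 19 TIPS-vanillin
Product: 21 syn-aldol adduct: (2S,3R)-2-aryloxy-3-hydroxy-3-[3-methoxy-4-(triisopropylsilyloxy)phenyl]propanoyl imide of the (S)-auxiliary, via dibutylboron Z-enolate 20 (not isolated)
Conditions: n-Bu2BOTf, Et3N, CH2Cl2, −78 → 0 °C; 19, −78 → 0 °C; pH 7 buffer, MeOH, H2O2, 0 °C
Reagents that add atoms: none
Why: Evans syn-aldol: soft enolisation touches only the imide and not the lactone, and the (Z)-boron enolate reacts through a closed chair transition state on the face away from the benzyl group of the (S)-auxiliary, which sets C8″ and C7″ in the syn (threo) sense needed and turns any residual antipode of the lactone core into a separable diastereomer.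

**Step 12**
Reactants: 21 syn-aldol adduct
Product: 22 bis-TIPS ether of the target with the free (7″R,8″R)-7″,9″-diol
Conditions: NaBH4, THF–H2O (4:1), 0 °C
Reagents that add atoms: none
Why: Reductive cleavage of an N-acyloxazolidinone with borohydride, in which the α-aryloxy imide carbonyl is much more electrophilic than the γ-lactone and should be taken to the primary alcohol without touching a stereocentre.

**Step 13**
Reactants: 22 bis-TIPS ether
Product: 23 target, (3R,4R)-3-{4-[(1R,2R)-1,3-dihydroxy-1-(4-hydroxy-3-methoxyphenyl)propan-2-yloxy]-3-methoxybenzyl}-4-(4-hydroxy-3-methoxybenzyl)dihydrofuran-2(3H)-one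
Conditions: TBAF, AcOH, THF, 0 °C
Reagents that add atoms: none
Why: Fluoride-induced cleavage of both aryl silyl ethers, buffered with acetic acid so that the phenols stay protonated and neither quinone methide formation at C7″ nor lactone epimerisation should set in.

**Compound list**

| No. | Name | SMILES | Role |
|---|---|---|---|
| 1 | eugenol | C=CCc1ccc(O)c(OC)c1 | starting material |
| 2 | eugenol TIPS ether | C=CCc1ccc(O[Si](C(C)C)(C(C)C)C(C)C)c(OC)c1 | intermediate |
| 3 | 4-benzyloxy-3-methoxybenzaldehyde | O=Cc1ccc(OCc2ccccc2)c(OC)c1 | starting material |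
| 4 | racemic 1-[4-(benzyloxy)-3-methoxyphenyl]prop-2-en-1-ol | C=CC(O)c1ccc(OCc2ccccc2)c(OC)c1 | intermediate |
| 5 | 1-[4-(benzyloxy)-3-methoxyphenyl]prop-2-en-1-one | C=CC(=O)c1ccc(OCc2ccccc2)c(OC)c1 | intermediate |
| 6 | (E)-1-[4-(benzyloxy)-3-methoxyphenyl]-4-[3-methoxy-4-(triisopropylsilyloxy)phenyl]but-2-en-1-one | COc1cc(C/C=C/C(=O)c2ccc(OCc3ccccc3)c(OC)c2)ccc1O[Si](C(C)C)(C(C)C)C(C)C | intermediate |
| 7 | chloromethyl chloroformate | ClCOC(Cl)=O | starting material |
| 8 | phenol | Oc1ccccc1 | starting material |
| 9 | chloromethyl phenyl carbonate | ClCOC(=O)Oc1ccccc1 | intermediate |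
| 10 | iodomethyl phenyl carbonate | ICOC(=O)Oc1ccccc1 | intermediate |
| 11 | bis{[(phenoxycarbonyl)oxy]methyl}zinc | O=C(OC[Zn]COC(=O)Oc1ccccc1)Oc1ccccc1 | intermediate |
| 12 | (Z)-zinc enolate of the (R)-configured open-chain conjugate adduct | COc1cc(C[C@@H](COC(=O)Oc2ccccc2)/C=C(\O[Zn]COC(=O)Oc2ccccc2)c2ccc(OCc3ccccc3)c(OC)c2)ccc1O[Si](C(C)C)(C(C)C)C(C)C | intermediate |
| 13 | (3S,4R)-3-[4-(benzyloxy)-3-methoxybenzoyl]-4-[3-methoxy-4-(triisopropylsilyloxy)benzyl]dihydrofuran-2(3H)-one | COc1cc(C[C@H]2COC(=O)[C@@H]2C(=O)c2ccc(OCc3ccccc3)c(OC)c2)ccc1O[Si](C(C)C)(C(C)C)C(C)C | intermediate |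
| 14 | (3R,4R)-3-(4-hydroxy-3-methoxybenzyl)-4-[3-methoxy-4-(triisopropylsilyloxy)benzyl]dihydrofuran-2(3H)-one | COc1cc(C[C@H]2COC(=O)[C@@H]2Cc2ccc(O)c(OC)c2)ccc1O[Si](C(C)C)(C(C)C)C(C)C | intermediate |
| 15 | (S)-4-benzyloxazolidin-2-one | O=C1N[C@@H](Cc2ccccc2)CO1 | starting material |
| 16 | (S)-4-benzyl-3-(2-bromoacetyl)oxazolidin-2-one | O=C1OC[C@H](Cc2ccccc2)N1C(=O)CBr | intermediate |
| 17 | aryloxyacetyl imide of 14 | COc1cc(C[C@H]2COC(=O)[C@@H]2Cc2ccc(OCC(=O)N3C(=O)OC[C@@H]3Cc3ccccc3)c(OC)c2)ccc1O[Si](C(C)C)(C(C)C)C(C)C | intermediate |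
| 18 | vanillin | O=Cc1ccc(O)c(OC)c1 | starting material |
| 19 | 3-methoxy-4-(triisopropylsilyloxy)benzaldehyde | O=Cc1ccc(O[Si](C(C)C)(C(C)C)C(C)C)c(OC)c1 | intermediate |
| 20 | dibutylboron (Z)-enolate of 17 | COc1cc(C[C@H]2COC(=O)[C@@H]2Cc2ccc(O/C=C(\OB(CCCC)CCCC)N3C(=O)OC[C@@H]3Cc3ccccc3)c(OC)c2)ccc1O[Si](C(C)C)(C(C)C)C(C)C | intermediate |
| 21 | (2S,3R)-syn-aldol imide | COc1cc(C[C@H]2COC(=O)[C@@H]2Cc2ccc(O[C@H](C(=O)N3C(=O)OC[C@@H]3Cc3ccccc3)[C@H](O)c3ccc(O[Si](C(C)C)(C(C)C)C(C)C)c(OC)c3)c(OC)c2)ccc1O[Si](C(C)C)(C(C)C)C(C)C | intermediate |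
| 22 | bis-TIPS ether of the target | COc1cc(C[C@H]2COC(=O)[C@@H]2Cc2ccc(O[C@H](CO)[C@H](O)c3ccc(O[Si](C(C)C)(C(C)C)C(C)C)c(OC)c3)c(OC)c2)ccc1O[Si](C(C)C)(C(C)C)C(C)C | intermediate |
| 23 | CNP0305334.1 | COc1cc(C[C@H]2COC(=O)[C@@H]2Cc2ccc(O[C@H](CO)[C@H](O)c3ccc(O)c(OC)c3)c(OC)c2)ccc1O | target |

**Step count**

- Total step count: 13.
- Longest linear sequence: 9 steps (3 → 4 → 5 → 6 → 13 → 14 → 17 → 21 → 22 → 23).

**Steps most likely to fail**

**Step 6 (Proposed new method).**
- What may go wrong: the chelated oxygenated methyl group may pass from zinc to copper too slowly. The zinc reagent may decay in a carbenoid manner or by a 1,2-acyl shift before it is consumed. Facial selectivity on an acyclic aryl enone may be insufficient.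
- Fallback: it uses known chemistry, sets out from 2 and comes back at 13. Compound 2 is combined with dichloroketene (Cl3CCOCl, Zn–Cu, Et2O) in a [2+2] cycloaddition to give racemic 2,2-dichloro-3-[3-methoxy-4-(triisopropylsilyloxy)benzyl]cyclobutanone F1. Zinc in acetic acid removes both chlorines and gives the prochiral 3-[3-methoxy-4-(triisopropylsilyloxy)benzyl]cyclobutanone F2. An enantioselective Baeyer–Villiger desymmetrisation with an (R)-selective Baeyer–Villiger monooxygenase gives (R)-4-[3-methoxy-4-(triisopropylsilyloxy)benzyl]dihydrofuran-2(3H)-one F3. Deprotonation with LiHMDS (2 equiv, THF, −78 °C) follows. C-acylation anti to the C4 substituent with 4-(benzyloxy)-3-methoxybenzoyl chloride F4, made from the commercial acid with oxalyl chloride, gives 13.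

**Step 7.**
- What may go wrong: the reduction may stall at the benzylic alcohol stage, because the p-oxygenated aryl ketone becomes a poor acceptor once the benzyl ether is lost. Forcing it with strong acid may cost the silyl ether.
- Fallback: it sets out from 13 and comes back at 14. NaBH4 (THF–MeOH, −20 °C) reduces the ketone to the 7′-hydroxy lactone F5, an epimer mixture at C7′. MsCl/Et3N converts it into the 7′-mesylate F6. DBU then induces E1cB elimination to the (E)-3-arylidene lactone F7. Neutral hydrogenation (H2, 1 atm, Pd/C, EtOAc) saturates the alkene and cleaves the benzyl ether, and DBU equilibration at C3 gives 14.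

**Step 12.**
- What may go wrong: competing reduction or opening of the lactone, and retro-aldol cleavage in the basic borohydride medium.
- Fallback: it sets out from 21 and comes back at 22. LiOH/H2O2 (THF–H2O, 0 °C) cleaves the imide to the (2S,3R)-2-aryloxy-3-hydroxy carboxylic acid F8, and acidic work-up recloses any opened lactone. BH3·SMe2 (THF, 0 °C) then reduces the free acid in preference to the lactone and gives 22.

**Further compounds**

F1 | step 6 | racemic 2,2-dichloro-3-[3-methoxy-4-(triisopropylsilyloxy)benzyl]cyclobutanone | COc1cc(CC2CC(=O)C2(Cl)Cl)ccc1O[Si](C(C)C)(C(C)C)C(C)C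
F2 | step 6 | 3-[3-methoxy-4-(triisopropylsilyloxy)benzyl]cyclobutanone | COc1cc(CC2CC(=O)C2)ccc1O[Si](C(C)C)(C(C)C)C(C)C
F3 | step 6 | (R)-4-[3-methoxy-4-(triisopropylsilyloxy)benzyl]dihydrofuran-2(3H)-one | COc1cc(C[C@H]2COC(=O)C2)ccc1O[Si](C(C)C)(C(C)C)C(C)C
F4 | step 6 | 4-(benzyloxy)-3-methoxybenzoyl chloride | O=C(Cl)c1ccc(OCc2ccccc2)c(OC)c1
F5 | step 7 | (3S,4R)-configured 7′-hydroxy lactone, epimer mixture at C7′ | COc1cc(C[C@H]2COC(=O)[C@@H]2C(O)c2ccc(OCc3ccccc3)c(OC)c2)ccc1O[Si](C(C)C)(C(C)C)C(C)C
F6 | step 7 | 7′-mesylate of the 7′-hydroxy lactone | COc1cc(C[C@H]2COC(=O)[C@@H]2C(OS(C)(=O)=O)c2ccc(OCc3ccccc3)c(OC)c2)ccc1O[Si](C(C)C)(C(C)C)C(C)C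
F7 | step 7 | (R,E)-3-[4-(benzyloxy)-3-methoxybenzylidene]-4-[3-methoxy-4-(triisopropylsilyloxy)benzyl]dihydrofuran-2(3H)-one | COc1cc(C[C@H]2COC(=O)/C2=C/c2ccc(OCc3ccccc3)c(OC)c2)ccc1O[Si](C(C)C)(C(C)C)C(C)C
F8 | step 12 | (2S,3R)-2-aryloxy-3-hydroxy-3-[3-methoxy-4-(triisopropylsilyloxy)phenyl]propanoic acid of the lactone core | COc1cc(C[C@H]2COC(=O)[C@@H]2Cc2ccc(O[C@H](C(=O)O)[C@H](O)c3ccc(O[Si](C(C)C)(C(C)C)C(C)C)c(OC)c3)c(OC)c2)ccc1O[Si](C(C)C)(C(C)C)C(C)C
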